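Start from the constants of the last step, intermediate E ⇌ product: its balance constant is 1.2 at −20 °C and its enthalpy is −46.0 kJ/mol, so each warmer flask holds that balance further towards intermediate E.

| flask | substrate | partner | temperature | time |
|---|---|---|---|---|
| Saturday's | 0.36 M | 1.20 equiv (fed, over 8.0 min) | 0 °C | 5.0 h |
| Thursday's | 0.36 M | 1.20 equiv (fed, over 8.0 min) | 20 °C | 5.0 h |
| Friday's | 0.36 M | 1.20 equiv (fed, over 8.0 min) | −20 °C | 5.0 h |
| Tuesday's | 0.36 M | 1.20 equiv (fed, over 8.0 min) | 40 °C | 5.0 h |

    intermediate B → intermediate E (k1 = 8.9 × 10⁻⁴ /min, Ea1 = 89.0 kJ/mol)
    substrate + partner → intermediate A (k2 = 1.2 /M/min, Ea2 = 38.0 kJ/mol)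
    substrate + partner ⇌ intermediate C (K3 = 48 /M, k3 = 0.037 /M/min, Ea3 = 43.0 kJ/mol, ΔH3 = 8.00 kJ/mol)
    intermediate A → intermediate B (k4 = 0.0061 /min, Ea4 = 87.0 kJ/mol)
    intermediate C → product (k5 = 0.014 /min, Ea5 = 83.0 kJ/mol)
    partner → decomposed reagent (k6 = 8.8 × 10⁻⁴ /min, Ea6 = 84.0 kJ/mol)
    substrate + product ⇌ idle adduct, settled at all times (K7 = 32 /M, ΔH7 = −7.00 kJ/mol)
    partner + intermediate C ⇌ intermediate D (K8 = 0.52 /M, k8 = 0.027 /M/min, Ea8 = 55.0 kJ/mol, ΔH8 = 7.00 kJ/mol)
    intermediate E ⇌ product (K9 = 1.2, k9 = 0.0070 /min, Ea9 = 80.0 kJ/mol, ΔH9 = −46.0 kJ/mol)
    (constants at −20 °C)

- percent here means substrate units held: one idle adduct counts as two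
- what is said of product includes idle adduct
- all constants are for −20 °C and move with temperature by the activation energies and enthalpies
- in an amount of product, one idle adduct counts as one product

- the best flask by amount of product, in percent of the substrate charged; "all alike" if 1.5 percentage points covers them all (Saturday's / Thursday's / Friday's / Tuesday's / all alike)
- amount of product at the end, in percent of the substrate charged, Saturday's
- amount of product at the end, in percent of the substrate charged, Thursday's
- amount of product at the end, in percent of the substrate charged, Friday's
- amount of product at the end, in percent of the substrate charged, Tuesday's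

Keep a ledger of the substrate, which is the limiting reagent on paper, since you charge 1.20 equiv of partner.

First entry: the fork. In Friday's flask, at −20 °C, substrate and partner react by the route to intermediate A or the route to intermediate C, and by their forward constants the second takes 2.99% of what reacts. Nearly all therefore enters the chain through intermediates A and B to intermediate E, and I book the other 2.99% as going by way of intermediate C to product.

Second entry: the chain. Its slower link is intermediate B going to intermediate E, whose constant at −20 °C lies below that of intermediate A going to intermediate B. In Friday's flask that link has a lifetime of 18.7 h, longer than the 5.0 h run. In Saturday's flask its constant rises to 0.0197 /min, so the lifetime falls to 0.846 h, well inside the run. Thursday's and Tuesday's are warmer, so I book their chains as finished too.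

Third entry: the pool. Call intermediate E plus product the pool. Inside it, in Saturday's flask, the balance has a constant of 0.242 and the forward constant is 0.113 /min. It relaxes in 1.72 min, far quicker than the chain feeds it. So take this fast step as being at balance and reckon with what it leaves free. The balance share, the balance constant divided by one plus that constant, is the part of the pool that is product once the balance stands; at −20 °C it is 54.5%.

Fourth entry: the warm flasks. With the whole charge booked into the pool, the product is the balance share itself. Saturday's gives 19.5%. Thursday's, with a constant of 0.0608, gives 5.73%. Tuesday's, with 0.0182, gives 1.79%. Tuesday's has an entry I leave open, the partner lost to decomposed reagent, which this figure does not count.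

Fifth entry: Friday's flask. Here the pool is still filling. Its balance lags by 77.9 min, which is not short against the run, so I take product to follow the pool as it stood that much earlier. By my reckoning the chain, feeding from intermediate B, had by then put 8.94% of the charge into the pool. Adding the direct share and applying the balance share gives 6.51%.

The books close with Saturday's as the best flask.

The forecast also named Saturday's, with 19.4%, 5.7%, 6.3% and 2.4% for Saturday's, Thursday's, Friday's and Tuesday's, on the ground that “the exothermic step caps product”.

The simulation gives Saturday's as the best flask, with 19.4% for Saturday's, 5.97% for Thursday's, 6.03% for Friday's and 2.51% for Tuesday's.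

Ten times the time shows which flasks have come to rest. Saturday's reads 19.5% after 50.0 h, against 19.4% at the end of the run, and Tuesday's reads 2.51% against 2.51%. Friday's has not come to rest at the end of the run: by 50.0 h its intermediate B has fallen from 68.5% to 7.94%, and its pool holds 42.2% as intermediate E and 49.9% as product. The balance share of that pool comes to 50.2%, and the product standing in Friday's flask then is 49.9%, up from 6.03%.

The numbers of this flask were set for the occasion; the rest is arithmetic.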